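Its constants were chosen freely; no experiment stands behind them.

Reckoned at full partner with the catalyst awake, coupling drains the left-handed substrate at 0.161 s⁻¹ while the racemization catalyst refills it at 0.147 s⁻¹, a near tie with which the meeting on this flask opened, over these charges and questions.

| setting | spring | dusk |
|---|---|---|
| left-handed substrate | 0.0050 M | 0.0050 M |
| coupling partner | 2.20 equiv | 2.20 equiv |
| racemization catalyst | 2.5 mol% | 2.5 mol% |
| precatalyst | 2 mol% | 2 mol% |
| right-handed substrate | 0.0050 M | 0.0050 M |
| time | 8.0 s | 15 s |

    coupling partner + free catalyst + left-handed substrate → free catalyst + left-handed product (k1 = 2.04 × 10⁵ M⁻² s⁻¹)
    coupling partner + free catalyst + right-handed substrate → free catalyst + right-handed product (k2 = 32800 M⁻² s⁻¹)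
    left-handed substrate + racemization catalyst ⇌ right-handed substrate + racemization catalyst, rate k3*[racemization catalyst]*[left-handed substrate] forward; the back reaction follows from the equilibrium constant (k3 = 1180 M⁻¹ s⁻¹)
    coupling partner + precatalyst → free catalyst + spent reagent (k4 = 65.5 M⁻¹ s⁻¹)
    free catalyst ⇌ dormant form (K5 = 0.396, k5 = 1.99 s⁻¹)

- free catalyst is single-handed; left-handed substrate and right-handed substrate are mirror images of each other, charged as a racemate, each of them at the stated concentration
- run time (spring): 8.0 s

- which of these there is most of at the end, counted by the substrate in it, spring (left-handed product / right-handed substrate / left-handed substrate / right-handed product)
- which of these there is most of at the end, counted by the substrate in it, dusk (left-handed product / right-handed substrate / left-handed substrate / right-handed product)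
- final amount of the leader among these, as a percentage of the left-handed substrate and right-handed substrate together charged, in spring
- final amount of the leader among these, as a percentage of the left-handed substrate and right-handed substrate together charged, in dusk

The chair asked for one number to carry, and I proposed treating the substrates as a racemate with a small correction. Each drain above is a pseudo-first-order constant, taken at full partner, on the left-handed charge, with the catalyst awake and split between free and dormant forms, and the right-handed drain is 0.0258 s⁻¹. I argued that the difference of the drains keeps opening a split which racemization pulls back with a half-life of 2.36 s, shorter than the spring run, so that the split holds near a steady size, and the difference over four times the refill gives 0.229 at full partner for the handedness gap, the excess of right-handed over left-handed substrate as a fraction of both together.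

A colleague asked what the pool of both substrates does, and I answered that it falls at the mean of the drains less half their difference times the gap, 0.0779 s⁻¹. The catalyst's advocate added that the precatalyst wakes after a mean 1.39 s, and that the partner, at 1.10 on the two substrates together, falls roughly with the pool, so that rate and gap both shrink with it.

My reckoning then left a pool of 66.0% in spring and 48.5% in dusk. Taking the product's split at the selectivity factor 6.22, I committed to more right-handed substrate than left-handed product in spring, 38.0% against 29.3%, and to the reverse in dusk, 44.3% against 27.0%.

The forecast gave left-handed product at 64% in spring and left-handed product at 75% in dusk, higher than my leaders and with another spring leader, holding that “the right-handed pool keeps feeding into left-handed product”.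

The flask gives right-handed substrate at 36.1% in spring and left-handed product at 45.6% in dusk.

In dusk at 5.55 s, left-handed substrate was leaving by coupling at 0.79 of its forward rate by racemization, and the gap scaled to the 49% of partner remaining at 15 s is 0.112, beside 0.124 read from the two substrates. In the neighbour of dusk charged with 0.8 mol% of precatalyst, the gap scaled by that loading and by its remaining 69% of partner is 0.0635, beside 0.0668 read there, and right-handed substrate leads that flask at 35.6%.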